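**Overview** (labdane numbering; ring A = C1–C5 and C10, ring B = C5–C10; "tetranorlabdane" means the skeleton without C13–C16)

- Cuts: C8=C17 (Cope elimination of a C17 dimethylamine), C12–C13 (B-alkyl Suzuki coupling, butenolide ring bought intact), C8–C17 and C9–C11 (Mannich capture and vinyl conjugate addition on a C7 enone whose oxygen is removed afterwards), C4–C18 (formaldehyde aldol), C4–C5 (intramolecular Michael addition), and ring B back to propanal, tert-butyl acrylate and methyl vinyl ketone.
- Enabling feature: H-5 and the C10 methyl are cis, C10 is quaternary and lies para to C7 across ring B, and C4 bears two identical CH2OH groups next to the C3 carbinol. Ring B can thus begin as an achiral 4-methyl-4-alkylcyclohexa-2,5-dienone (carbonyl = C7) and C4 as the α-carbon of a tethered β-keto ester that closes ring A onto C5.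
- Forward order: ring B (Robinson annulation, dehydrogenation), ring A (Michael closure), ring A oxygen pattern, C9 and C8 appendages directed by the C7 carbonyl, C7 deoxygenation, butenolide, exocyclic alkene, desilylation.
- Stereochemistry: C5 and C10 from the catalyst's choice between the two enone arms (cis fusion imposed by the tether); C3 from oxazaborolidine reagent control; C9 from axial cuprate attack on the face of the C10 methyl; C4, C7 and C8 are stereogenic only in passing.

Key step: step 7

Assumption: the quinine-derived thiourea is taken to select the enone arm that leads to the (5R,10S) series (its quinidine-derived pseudo-enantiomer replaces it if the first run shows the opposite sense), and formaldehyde is taken to enter C4 on the H-5 face (the C4 epimer would converge at 22).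

Step 1
Reactants: 1 propanal; 2 pyrrolidine
Product: 3 1-[(E)-prop-1-en-1-yl]pyrrolidine
Conditions: K2CO3, neat, 0 °C → rt; distillation under reduced pressure
Reagents that add atoms: none
Why: Condensation of an unhindered aldehyde with a secondary amine gives the enamine (Stork enamine formation), K2CO3 taking up the water and the intermediate aminal cracking on distillation.

Step 2
Reactants: 3 1-[(E)-prop-1-en-1-yl]pyrrolidine; 4 tert-butyl acrylate
Product: 6 tert-butyl 4-methyl-5-oxopentanoate (racemic), via enamine 5 (not isolated)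
Conditions: MeCN, reflux; then AcOH, H2O, rt
Reagents that add atoms: water, O
Why: Stork enamine Michael addition, in which the enamine β-carbon adds once to the acrylate (the more hindered product enamine 5 does not take up a second acrylate) and mild aqueous acid frees the aldehyde without touching the tert-butyl ester; the racemic centre is erased in step 4.

Step 3
Reactants: 6 tert-butyl 4-methyl-5-oxopentanoate; 7 methyl vinyl ketone
Product: 9 tert-butyl 3-(1-methyl-4-oxocyclohex-2-en-1-yl)propanoate (racemic), via keto aldehyde 8 (not isolated)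
Conditions: KOH (0.2 equiv), EtOH, 0 °C (7 added slowly) → rt; then 60 °C
Reagents that add atoms: none
Why: Base-mediated Robinson annulation, in which the enolate formed at the single α-CH of the aldehyde adds to the enone (Michael addition) and builds the quaternary carbon, and the methyl ketone enolate of 8 then closes ring B by aldol condensation onto the aldehyde, which can no longer enolise; the tert-butyl ester resists substoichiometric hydroxide at these temperatures.

Step 4
Reactants: 9 tert-butyl 3-(1-methyl-4-oxocyclohex-2-en-1-yl)propanoate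
Product: 10 tert-butyl 3-(1-methyl-4-oxocyclohexa-2,5-dien-1-yl)propanoate
Conditions: DDQ (2,3-dichloro-5,6-dicyano-1,4-benzoquinone), 1,4-dioxane, reflux
Reagents that add atoms: none
Why: DDQ dehydrogenation of a 4,4-disubstituted cyclohexenone at its α′,β′ positions is the standard entry to cross-conjugated dienones, the quaternary carbon blocking aromatisation, and the product is achiral (mirror plane through C7 and C10).

Step 5
Reactants: 10 tert-butyl 3-(1-methyl-4-oxocyclohexa-2,5-dien-1-yl)propanoate
Product: 11 3-(1-methyl-4-oxocyclohexa-2,5-dien-1-yl)propanoic acid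
Conditions: CF3CO2H, CH2Cl2 (1:4), 0 °C → rt, short reaction time
Reagents that add atoms: none
Why: Acidolysis of the tert-butyl ester (loss of isobutene) proceeds in the cold, well below the acidity and temperature at which 4,4-dialkyl dienones undergo dienone–phenol rearrangement.

Step 6
Reactants: 11 3-(1-methyl-4-oxocyclohexa-2,5-dien-1-yl)propanoic acid; 12 potassium monomethyl malonate
Product: 15 methyl 5-(1-methyl-4-oxocyclohexa-2,5-dien-1-yl)-3-oxopentanoate, via acyl imidazolide 13 (not isolated), via acylmalonic acid 14 (not isolated)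
Conditions: 1,1'-carbonyldiimidazole, THF, rt; then 12, MgCl2, Et3N, MeCN, rt → 40 °C; cold 1 M HCl work-up
Reagents that add atoms: none
Why: Masamune–Brooks homologation, in which the acyl imidazolide C-acylates the magnesium enolate of the malonate half-ester and decarboxylation of 14 leaves the β-keto ester, the chelated magnesium enolate being too weak a Michael donor to attack the dienone before the chiral catalyst is present.

Step 7
Reactants: 15 methyl 5-(1-methyl-4-oxocyclohexa-2,5-dien-1-yl)-3-oxopentanoate
Product: 16 methyl (4aS,8aR)-2-hydroxy-4a-methyl-7-oxo-3,4,4a,7,8,8a-hexahydronaphthalene-1-carboxylate (enol form; labdane C5 R and C10 S; cis ring fusion)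
Conditions: N-[3,5-bis(trifluoromethyl)phenyl]-N'-[(8α,9S)-6'-methoxycinchonan-9-yl]thiourea (10 mol %), toluene, −20 °C
Reagents that add atoms: none
Why: The quinuclidine nitrogen of the catalyst removes the acidic C4 proton of the β-keto ester while the thiourea N–H groups hold the dienone carbonyl by hydrogen bonding, the C4 enolate carbon adds in a Michael sense to C5, one of the two enantiotopic β-carbons, and the resulting C6–C7 enolate is protonated at C6 to leave the C8=C9 enone. The closest known reaction type is the organocatalytic desymmetrising intramolecular Michael addition of tethered stabilised carbon nucleophiles (1,3-dicarbonyl, bis-sulfonyl, nitronate or enamine donors) to 4,4-disubstituted cyclohexa-2,5-dienones, which gives cis-fused bicyclic enones; the all-carbon β-keto ester tether used here is a new substrate for it. Ring A closes by a 6-exo-trig attack (new C4–C5 bond, the attacked C5=C6 bond lying outside the new ring); attack through C2 would need a four-membered ring and attack at the C7 carbonyl a bridged one. C5 and C10 become stereogenic in the same event: their absolute configuration (5R,10S) is set by the catalyst choosing one enone arm, and their cis relation by the three-carbon tether, which can reach C5 only on the face of C10 from which it hangs. The selectivity required is therefore enantiotopic-group selection alone, because the mirror plane through C7 and C10 makes the two arms chemically identical, carbon attack is the thermodynamic outcome of a soft enolate on a soft acceptor (any oxygen adduct can revert), and the product rests as a hydrogen-bonded enol of the β-keto ester, which disfavours retro-Michael opening and so protects the enantiomeric purity.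

Step 8
Reactants: 16 methyl (4aS,8aR)-2-hydroxy-4a-methyl-7-oxo-3,4,4a,7,8,8a-hexahydronaphthalene-1-carboxylate
Product: 17 methyl (1S,4aS,8aR)-1-(hydroxymethyl)-4a-methyl-2,7-dioxo-1,2,3,4,4a,7,8,8a-octahydronaphthalene-1-carboxylate
Conditions: 37% aq. CH2O, KHCO3 (0.2 equiv), THF, 0 °C → rt
Reagents that add atoms: formaldehyde, C=O
Why: Aldol hydroxymethylation of the doubly activated C4 under bicarbonate conditions too mild to enolise C6; formaldehyde should enter on the H-5 face because the other face of the C3–C4 enolate is screened by C6 or C9 in either half-chair, and the C4 configuration loses all consequence once both arms are CH2OTBS (compound 22).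

Step 9
Reactants: 17 methyl (1S,4aS,8aR)-1-(hydroxymethyl)-4a-methyl-2,7-dioxo-1,2,3,4,4a,7,8,8a-octahydronaphthalene-1-carboxylate
Product: 18 methyl (1S,4aS,8aR)-1-{[(tert-butyldimethylsilyl)oxy]methyl}-4a-methyl-2,7-dioxo-1,2,3,4,4a,7,8,8a-octahydronaphthalene-1-carboxylate
Conditions: TBSCl, imidazole, CH2Cl2, 0 °C
Reagents that add atoms: tert-butyldimethylsilyl chloride, CC(C)(C)[Si](C)(C)Cl
Why: Routine silylation of a primary alcohol, which also stops retro-aldol loss of formaldehyde and removes the hydroxyl that could otherwise deliver hydride to the wrong face of C3.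

Step 10
Reactants: 18 methyl (1S,4aS,8aR)-1-{[(tert-butyldimethylsilyl)oxy]methyl}-4a-methyl-2,7-dioxo-1,2,3,4,4a,7,8,8a-octahydronaphthalene-1-carboxylate
Product: 19 methyl (1S,2R,4aS,8aR)-1-{[(tert-butyldimethylsilyl)oxy]methyl}-2,7-dihydroxy-4a-methyl-1,2,3,4,4a,7,8,8a-octahydronaphthalene-1-carboxylate (C7 carbinol as epimers)
Conditions: (S)-Me-CBS oxazaborolidine [(S)-1-methyl-3,3-diphenyltetrahydro-1H,3H-pyrrolo[1,2-c][1,3,2]oxazaborole] (0.5 equiv), catecholborane, toluene, −78 → −30 °C; MeOH, then aq. NaOH
Reagents that add atoms: none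
Why: Corey–Bakshi–Shibata reduction under reagent control, in which the C3 ketone binds the oxazaborolidine boron anti to its larger flank (the quaternary C4) and the nitrogen-bound borane delivers hydride to the face remote from H-5, setting 3R (hydroxyl cis to H-5 and the C10 methyl) against the substrate's own preference for attack on the H-5 face, while the C7 enone is reduced 1,2 to an allylic alcohol whose configuration does not matter.

Step 11
Reactants: 19 methyl (1S,2R,4aS,8aR)-1-{[(tert-butyldimethylsilyl)oxy]methyl}-2,7-dihydroxy-4a-methyl-1,2,3,4,4a,7,8,8a-octahydronaphthalene-1-carboxylate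
Product: 20 (1S,2R,4aS,8aR)-1-{[(tert-butyldimethylsilyl)oxy]methyl}-1-(hydroxymethyl)-4a-methyl-1,2,3,4,4a,7,8,8a-octahydronaphthalene-2,7-diol (C7 epimers)
Conditions: LiBH4, THF, MeOH (1 equiv), 0 °C → rt
Reagents that add atoms: none
Why: Borohydride reduction of the methyl ester to the primary alcohol (C19), assisted by the neighbouring alkoxides, leaves the isolated alkene and the silyl ether alone, and a silyl shift among the ring A oxygens would be harmless since all three are silylated in step 13.

Step 12
Reactants: 20 (1S,2R,4aS,8aR)-1-{[(tert-butyldimethylsilyl)oxy]methyl}-1-(hydroxymethyl)-4a-methyl-1,2,3,4,4a,7,8,8a-octahydronaphthalene-2,7-diol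
Product: 21 (4aS,7R,8S,8aR)-8-{[(tert-butyldimethylsilyl)oxy]methyl}-7-hydroxy-8-(hydroxymethyl)-4a-methyl-4a,5,6,7,8,8a-hexahydronaphthalen-2(1H)-one
Conditions: MnO2 (activated, excess), CH2Cl2, rt
Reagents that add atoms: none
Why: MnO2 allylic oxidation touches only the C7 carbinol, returning the enone and leaving the saturated secondary and primary alcohols untouched.

Step 13
Reactants: 21 (4aS,7R,8S,8aR)-8-{[(tert-butyldimethylsilyl)oxy]methyl}-7-hydroxy-8-(hydroxymethyl)-4a-methyl-4a,5,6,7,8,8a-hexahydronaphthalen-2(1H)-one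
Product: 22 (4aS,7R,8aR)-7-[(tert-butyldimethylsilyl)oxy]-8,8-bis{[(tert-butyldimethylsilyl)oxy]methyl}-4a-methyl-4a,5,6,7,8,8a-hexahydronaphthalen-2(1H)-one
Conditions: TBSOTf, 2,6-lutidine, CH2Cl2, −78 → 0 °C
Reagents that add atoms: tert-butyldimethylsilyl triflate, CC(C)(C)[Si](C)(C)OS(=O)(=O)C(F)(F)F
Why: The silyl triflate silylates the hindered secondary C3 and neopentyl C19 hydroxyls faster than it enol-silylates the enone at low temperature, and C4 now carries two identical groups and is no longer stereogenic.

Step 14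
Reactants: 22 (4aS,7R,8aR)-7-[(tert-butyldimethylsilyl)oxy]-8,8-bis{[(tert-butyldimethylsilyl)oxy]methyl}-4a-methyl-4a,5,6,7,8,8a-hexahydronaphthalen-2(1H)-one; 23 vinylmagnesium bromide
Product: 25 (3R,5R,9R,10S)-3,18,19-tris(tert-butyldimethylsilyloxy)-17-(dimethylamino)-13,14,15,16-tetranorlabd-11-en-7-one (C8 epimers), via silyl enol ether 24 (not isolated)
Conditions: 23, CuBr·SMe2 (20 mol %), Me3SiCl, THF, −78 → −40 °C; pentane, cold aq. NaHCO3 wash; then CH2=NMe2+ I−, CH2Cl2, rt; aq. NaHCO3
Reagents that add atoms: N,N-dimethylmethyleneiminium iodide (Eschenmoser's salt), C=[N+](C)C.[I-]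
Why: Copper-catalysed, Me3SiCl-accelerated conjugate addition of the vinyl Grignard reagent occurs axially at C9 anti to the pseudo-axial C1 branch (the bulky C4 being equatorial on ring B), that is on the face of the C10 methyl and H-5 (9R), and the regiodefined C7–C8 silyl enol ether 24 then undergoes a Mannich reaction with Eschenmoser's salt at C8, whose configuration is immaterial because it becomes sp2 in step 19.

Step 15
Reactants: 25 (3R,5R,9R,10S)-3,18,19-tris(tert-butyldimethylsilyloxy)-17-(dimethylamino)-13,14,15,16-tetranorlabd-11-en-7-one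
Product: 26 (3R,5R,9R,10S)-3,18,19-tris(tert-butyldimethylsilyloxy)-17-(dimethylamino)-13,14,15,16-tetranorlabd-11-en-7-ol (epimers at C7/C8)
Conditions: NaBH4, MeOH, 0 °C
Reagents that add atoms: none
Why: Borohydride reduction of the ketone of a Mannich base to the γ-amino alcohol is routine at 0 °C, where β-elimination of dimethylamine does not compete, and the C7 configuration is irrelevant.

Step 16
Reactants: 26 (3R,5R,9R,10S)-3,18,19-tris(tert-butyldimethylsilyloxy)-17-(dimethylamino)-13,14,15,16-tetranorlabd-11-en-7-ol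
Product: 27 O-[(3R,5R,9R,10S)-3,18,19-tris(tert-butyldimethylsilyloxy)-17-(dimethylamino)-13,14,15,16-tetranorlabd-11-en-7-yl] 1H-imidazole-1-carbothioate (epimers at C7/C8)
Conditions: 1,1'-thiocarbonyldiimidazole, DMAP (cat.), 1,2-dichloroethane, 70 °C
Reagents that add atoms: 1,1'-thiocarbonyldiimidazole, S=C(n1ccnc1)n1ccnc1
Why: Thioacylation of the secondary alcohol gives the Barton–McCombie precursor, and this reagent is chosen because it leaves a tertiary amine alone, whereas a chlorothionoformate or the methyl iodide of a xanthate synthesis would attack the NMe2 group.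

Step 17
Reactants: 27 O-[(3R,5R,9R,10S)-3,18,19-tris(tert-butyldimethylsilyloxy)-17-(dimethylamino)-13,14,15,16-tetranorlabd-11-en-7-yl] 1H-imidazole-1-carbothioate
Product: 28 (3R,5R,9R,10S)-3,18,19-tris(tert-butyldimethylsilyloxy)-N,N-dimethyl-13,14,15,16-tetranorlabd-11-en-17-amine (C8 epimers)
Conditions: Bu3SnH, AIBN (cat.), toluene, 100 °C
Reagents that add atoms: none
Why: Barton–McCombie deoxygenation, in which the stannyl radical adds to C=S and the secondary C7 radical is reduced by the tin hydride faster than it can engage the vinyl group (only 4-exo or 5-endo closures would be open to it), giving the C7 methylene.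

Step 18
Reactants: 28 (3R,5R,9R,10S)-3,18,19-tris(tert-butyldimethylsilyloxy)-N,N-dimethyl-13,14,15,16-tetranorlabd-11-en-17-amine; 29 3-bromo-2(5H)-furanone
Product: 31 (3R,5R,9R,10S)-3,18,19-tris(tert-butyldimethylsilyloxy)-17-(dimethylamino)labd-13-en-16,15-olide (C8 epimers), via alkylborane 30 (not isolated)
Conditions: 9-BBN-H (9-borabicyclo[3.3.1]nonane, 2.5 equiv), THF, rt → 50 °C; then 3 M aq. Cs2CO3, 29, Pd(dppf)Cl2 {[1,1'-bis(diphenylphosphino)ferrocene]dichloropalladium, 10 mol %}, AsPh3 (10 mol %), DMF, rt
Reagents that add atoms: none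
Why: The vinyl group is the only alkene at this stage, so anti-Markovnikov hydroboration places boron on C12 (excess borane covering any reversible coordination to the amine), and B-alkyl Suzuki–Miyaura coupling with the α-bromobutenolide (zerovalent palladium formed in the flask) makes C12–C13 with the lactone ring intact.

Step 19
Reactants: 31 (3R,5R,9R,10S)-3,18,19-tris(tert-butyldimethylsilyloxy)-17-(dimethylamino)labd-13-en-16,15-olide
Product: 33 (3R,5R,9R,10S)-3,18,19-tris(tert-butyldimethylsilyloxy)labda-8(17),13-dien-16,15-olide, via amine N-oxide 32 (not isolated)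
Conditions: mCPBA (1.05 equiv), CH2Cl2, −20 °C; filtration through basic alumina; then toluene, 110 °C
Reagents that add atoms: none
Why: The tertiary amine is the only site that reacts with one equivalent of peracid in the cold (the butenolide alkene is electron-poor), and the N-oxide then undergoes thermal syn Cope elimination through its single β-hydrogen, C8–H, so that both C8 epimers converge on the 8(17)-exocyclic alkene.

Step 20
Reactants: 33 (3R,5R,9R,10S)-3,18,19-tris(tert-butyldimethylsilyloxy)labda-8(17),13-dien-16,15-olide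
Product: 34 (3R,5R,9R,10S)-3,18,19-trihydroxylabda-8(17),13-dien-16,15-olide (H-5 cis to the C10 methyl; CNP0146463.1)
Conditions: HF·pyridine, pyridine, THF, 0 °C → rt
Reagents that add atoms: none
Why: Fluoride-mediated desilylation cleaves the three silyl ethers under buffered conditions that neither isomerise the exocyclic alkene nor open the butenolide, releasing the triol with all four stereocentres as set in steps 7, 10 and 14.

**Compound list**

1 | propanal | CCC=O | starting material
2 | pyrrolidine | C1CCNC1 | starting material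
3 | 1-[(E)-prop-1-en-1-yl]pyrrolidine | C/C=C/N1CCCC1 | intermediate
4 | tert-butyl acrylate | C=CC(=O)OC(C)(C)C | starting material
5 | tert-butyl 4-methyl-5-(pyrrolidin-1-yl)pent-4-enoate (enamine, not isolated) | CC(CCC(=O)OC(C)(C)C)=CN1CCCC1 | intermediate
6 | tert-butyl 4-methyl-5-oxopentanoate (racemic) | O=CC(C)CCC(=O)OC(C)(C)C | intermediate
7 | methyl vinyl ketone | CC(=O)C=C | starting material
8 | tert-butyl 4-formyl-4-methyl-7-oxooctanoate (racemic, not isolated) | O=CC(C)(CCC(C)=O)CCC(=O)OC(C)(C)C | intermediate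
9 | tert-butyl 3-(1-methyl-4-oxocyclohex-2-en-1-yl)propanoate (racemic) | CC1(CCC(=O)OC(C)(C)C)C=CC(=O)CC1 | intermediate
10 | tert-butyl 3-(1-methyl-4-oxocyclohexa-2,5-dien-1-yl)propanoate | CC1(CCC(=O)OC(C)(C)C)C=CC(=O)C=C1 | intermediate
11 | 3-(1-methyl-4-oxocyclohexa-2,5-dien-1-yl)propanoic acid | CC1(CCC(=O)O)C=CC(=O)C=C1 | intermediate
12 | potassium monomethyl malonate | COC(=O)CC(=O)[O-].[K+] | starting material
13 | 4-[3-(1H-imidazol-1-yl)-3-oxopropyl]-4-methylcyclohexa-2,5-dien-1-one (acyl imidazolide, not isolated) | CC1(CCC(=O)n2ccnc2)C=CC(=O)C=C1 | intermediate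
14 | 2-(methoxycarbonyl)-5-(1-methyl-4-oxocyclohexa-2,5-dien-1-yl)-3-oxopentanoic acid (not isolated) | COC(=O)C(C(=O)O)C(=O)CCC1(C)C=CC(=O)C=C1 | intermediate
15 | methyl 5-(1-methyl-4-oxocyclohexa-2,5-dien-1-yl)-3-oxopentanoate | COC(=O)CC(=O)CCC1(C)C=CC(=O)C=C1 | intermediate
16 | methyl (4aS,8aR)-2-hydroxy-4a-methyl-7-oxo-3,4,4a,7,8,8a-hexahydronaphthalene-1-carboxylate (enol form) | O=C1C[C@H]2C(C(=O)OC)=C(O)CC[C@@]2(C)C=C1 | intermediate
17 | methyl (1S,4aS,8aR)-1-(hydroxymethyl)-4a-methyl-2,7-dioxo-1,2,3,4,4a,7,8,8a-octahydronaphthalene-1-carboxylate | O=C1C[C@H]2[C@@](CO)(C(=O)OC)C(=O)CC[C@@]2(C)C=C1 | intermediate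
18 | methyl (1S,4aS,8aR)-1-{[(tert-butyldimethylsilyl)oxy]methyl}-4a-methyl-2,7-dioxo-1,2,3,4,4a,7,8,8a-octahydronaphthalene-1-carboxylate | O=C1C[C@H]2[C@@](CO[Si](C)(C)C(C)(C)C)(C(=O)OC)C(=O)CC[C@@]2(C)C=C1 | intermediate
19 | methyl (1S,2R,4aS,8aR)-1-{[(tert-butyldimethylsilyl)oxy]methyl}-2,7-dihydroxy-4a-methyl-1,2,3,4,4a,7,8,8a-octahydronaphthalene-1-carboxylate (C7 epimers) | OC1C[C@H]2[C@@](CO[Si](C)(C)C(C)(C)C)(C(=O)OC)[C@H](O)CC[C@@]2(C)C=C1 | intermediate
20 | (1S,2R,4aS,8aR)-1-{[(tert-butyldimethylsilyl)oxy]methyl}-1-(hydroxymethyl)-4a-methyl-1,2,3,4,4a,7,8,8a-octahydronaphthalene-2,7-diol (C7 epimers) | OC1C[C@H]2[C@@](CO[Si](C)(C)C(C)(C)C)(CO)[C@H](O)CC[C@@]2(C)C=C1 | intermediate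
21 | (4aS,7R,8S,8aR)-8-{[(tert-butyldimethylsilyl)oxy]methyl}-7-hydroxy-8-(hydroxymethyl)-4a-methyl-4a,5,6,7,8,8a-hexahydronaphthalen-2(1H)-one | O=C1C[C@H]2[C@@](CO[Si](C)(C)C(C)(C)C)(CO)[C@H](O)CC[C@@]2(C)C=C1 | intermediate
22 | (4aS,7R,8aR)-7-[(tert-butyldimethylsilyl)oxy]-8,8-bis{[(tert-butyldimethylsilyl)oxy]methyl}-4a-methyl-4a,5,6,7,8,8a-hexahydronaphthalen-2(1H)-one | O=C1C[C@H]2C(CO[Si](C)(C)C(C)(C)C)(CO[Si](C)(C)C(C)(C)C)[C@H](O[Si](C)(C)C(C)(C)C)CC[C@@]2(C)C=C1 | intermediate
23 | vinylmagnesium bromide | C=C[Mg]Br | starting material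
24 | (3R,5R,9R,10S)-3,18,19-tris(tert-butyldimethylsilyloxy)-7-(trimethylsilyloxy)-13,14,15,16,17-pentanorlabda-7,11-diene (silyl enol ether, not isolated) | C1=C(O[Si](C)(C)C)C[C@H]2C(CO[Si](C)(C)C(C)(C)C)(CO[Si](C)(C)C(C)(C)C)[C@H](O[Si](C)(C)C(C)(C)C)CC[C@@]2(C)[C@@H]1C=C | intermediate
25 | (3R,5R,9R,10S)-3,18,19-tris(tert-butyldimethylsilyloxy)-17-(dimethylamino)-13,14,15,16-tetranorlabd-11-en-7-one (C8 epimers) | CN(C)CC1C(=O)C[C@H]2C(CO[Si](C)(C)C(C)(C)C)(CO[Si](C)(C)C(C)(C)C)[C@H](O[Si](C)(C)C(C)(C)C)CC[C@@]2(C)[C@@H]1C=C | intermediate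
26 | (3R,5R,9R,10S)-3,18,19-tris(tert-butyldimethylsilyloxy)-17-(dimethylamino)-13,14,15,16-tetranorlabd-11-en-7-ol (epimers at C7/C8) | CN(C)CC1C(O)C[C@H]2C(CO[Si](C)(C)C(C)(C)C)(CO[Si](C)(C)C(C)(C)C)[C@H](O[Si](C)(C)C(C)(C)C)CC[C@@]2(C)[C@@H]1C=C | intermediate
27 | O-[(3R,5R,9R,10S)-3,18,19-tris(tert-butyldimethylsilyloxy)-17-(dimethylamino)-13,14,15,16-tetranorlabd-11-en-7-yl] 1H-imidazole-1-carbothioate (epimers at C7/C8) | CN(C)CC1C(OC(=S)n3ccnc3)C[C@H]2C(CO[Si](C)(C)C(C)(C)C)(CO[Si](C)(C)C(C)(C)C)[C@H](O[Si](C)(C)C(C)(C)C)CC[C@@]2(C)[C@@H]1C=C | intermediate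
28 | (3R,5R,9R,10S)-3,18,19-tris(tert-butyldimethylsilyloxy)-N,N-dimethyl-13,14,15,16-tetranorlabd-11-en-17-amine (C8 epimers) | CN(C)CC1CC[C@H]2C(CO[Si](C)(C)C(C)(C)C)(CO[Si](C)(C)C(C)(C)C)[C@H](O[Si](C)(C)C(C)(C)C)CC[C@@]2(C)[C@@H]1C=C | intermediate
29 | 3-bromo-2(5H)-furanone | O=C1OCC=C1Br | starting material
30 | (3R,5R,9R,10S)-12-(9-borabicyclo[3.3.1]nonan-9-yl)-3,18,19-tris(tert-butyldimethylsilyloxy)-N,N-dimethyl-13,14,15,16-tetranorlabdan-17-amine (alkylborane, not isolated) | CN(C)CC1CC[C@H]2C(CO[Si](C)(C)C(C)(C)C)(CO[Si](C)(C)C(C)(C)C)[C@H](O[Si](C)(C)C(C)(C)C)CC[C@@]2(C)[C@@H]1CCB3C4CCCC3CCC4 | intermediate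
31 | (3R,5R,9R,10S)-3,18,19-tris(tert-butyldimethylsilyloxy)-17-(dimethylamino)labd-13-en-16,15-olide (C8 epimers) | CN(C)CC1CC[C@H]2C(CO[Si](C)(C)C(C)(C)C)(CO[Si](C)(C)C(C)(C)C)[C@H](O[Si](C)(C)C(C)(C)C)CC[C@@]2(C)[C@@H]1CCC1=CCOC1=O | intermediate
32 | N-oxide of 31 (not isolated) | C[N+](C)([O-])CC1CC[C@H]2C(CO[Si](C)(C)C(C)(C)C)(CO[Si](C)(C)C(C)(C)C)[C@H](O[Si](C)(C)C(C)(C)C)CC[C@@]2(C)[C@@H]1CCC1=CCOC1=O | intermediate
33 | (3R,5R,9R,10S)-3,18,19-tris(tert-butyldimethylsilyloxy)labda-8(17),13-dien-16,15-olide | C=C1CC[C@H]2C(CO[Si](C)(C)C(C)(C)C)(CO[Si](C)(C)C(C)(C)C)[C@H](O[Si](C)(C)C(C)(C)C)CC[C@@]2(C)[C@@H]1CCC1=CCOC1=O | intermediate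
34 | (3R,5R,9R,10S)-3,18,19-trihydroxylabda-8(17),13-dien-16,15-olide, cis-fused (CNP0146463.1) | C=C1CC[C@H]2C(CO)(CO)[C@H](O)CC[C@@]2(C)[C@@H]1CCC1=CCOC1=O | target

**Step count**

Total step count: 20. Longest linear sequence: 20 steps (1 → 34); the route is fully linear, the other starting materials entering as bought reagents.

**Steps most likely to fail**

1. Step 7. The catalyst may discriminate the two enantiotopic enone arms poorly with this untested all-carbon tether, or slow reversible ring opening may erode the enantiomeric purity.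
   Fallback (resolution in place of asymmetric catalysis): setting out from 15, closure with an achiral base (DBU, MeCN, rt) gives the racemic cis-fused keto ester F1. Condensation of its β-keto ester with (R)-1-phenylethylamine (toluene, cat. AcOH, 4 Å molecular sieves) gives two diastereomeric hydrogen-bonded enamino esters, which are separated by crystallisation or chromatography. The diastereomer of the (5R,10S) series, the enamino ester F2, is hydrolysed with aqueous AcOH in THF and comes back to the route at 16, at the cost of at most half of the material.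

2. Step 10. The reagent control of the oxazaborolidine is opposed by the substrate's own facial bias at a hindered ketone, so facial selectivity at C3 may be poor or the reduction slow.
   Fallback (hydride delivered from inside the molecule): setting out from 18, LiAlH4 (THF, 0 °C) reduces the ester and both ketones without regard to C3 and gives the triol as a C3 epimer mixture F3. MnO2 restores the enone and gives the enone diol as a C3 epimer mixture F4. The secondary C3 carbinol of the 1,3-diol is then oxidised selectively through its dibutylstannylene acetal (Bu2SnO, toluene, reflux; then N-bromosuccinimide, CHCl3) to the β-hydroxy ketone F5. Its free C19 hydroxymethyl group lies trans to H-5, on the face from which hydride must arrive, so Saksena–Evans reduction (Me4NBH(OAc)3, MeCN–AcOH, −30 °C) delivers hydride from that hydroxyl, leaves the enone alone, and comes back to the route at 21 as one C3 epimer. Were formaldehyde to have entered C4 from the other face in step 8, the same directed reduction would be applied to 17 before silylation.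

3. Step 14. The hindered silyl enol ether may fail to capture the iminium ion and simply lose silicon to give the C8-unsubstituted ketone, after which the enolate regiochemistry cannot be regained; attack on the wrong face of C9 is the lesser concern.
   Fallback (C8–C17 bond made first by cross-coupling): setting out from 22, α-iodination (I2, pyridine, CH2Cl2) gives the 8-iodo enone F6. Suzuki–Miyaura coupling with potassium [(dimethylamino)methyl]trifluoroborate (Pd(OAc)2, 2-dicyclohexylphosphino-2',4',6'-triisopropylbiphenyl, Cs2CO3, THF–H2O, 80 °C) gives the 8-[(dimethylamino)methyl] enone F7. The same copper-catalysed vinyl addition, now followed only by aqueous protonation of the enolate, comes back to the route at 25.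

**Further compounds**

F1 | step 7 | racemic methyl 2-hydroxy-4a-methyl-7-oxo-3,4,4a,7,8,8a-hexahydronaphthalene-1-carboxylate (16 with its enantiomer; SMILES of the enantiomer) | O=C1C[C@@H]2C(C(=O)OC)=C(O)CC[C@]2(C)C=C1
F2 | step 7 | methyl (4aS,8aR)-4a-methyl-7-oxo-2-{[(1R)-1-phenylethyl]amino}-3,4,4a,7,8,8a-hexahydronaphthalene-1-carboxylate | O=C1C[C@H]2C(C(=O)OC)=C(N[C@H](C)c3ccccc3)CC[C@@]2(C)C=C1
F3 | step 10 | triol 20 as a mixture of C3 epimers (and C7 epimers) | OC1C[C@H]2[C@@](CO[Si](C)(C)C(C)(C)C)(CO)C(O)CC[C@@]2(C)C=C1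
F4 | step 10 | enone diol 21 as a mixture of C3 epimers | O=C1C[C@H]2[C@@](CO[Si](C)(C)C(C)(C)C)(CO)C(O)CC[C@@]2(C)C=C1
F5 | step 10 | (4aS,8S,8aR)-8-{[(tert-butyldimethylsilyl)oxy]methyl}-8-(hydroxymethyl)-4a-methyl-4a,5,8,8a-tetrahydronaphthalene-2,7(1H,6H)-dione | O=C1C[C@H]2[C@@](CO[Si](C)(C)C(C)(C)C)(CO)C(=O)CC[C@@]2(C)C=C1
F6 | step 14 | (4aR,7R,8aR)-7-[(tert-butyldimethylsilyl)oxy]-8,8-bis{[(tert-butyldimethylsilyl)oxy]methyl}-3-iodo-4a-methyl-4a,5,6,7,8,8a-hexahydronaphthalen-2(1H)-one | O=C1C[C@H]2C(CO[Si](C)(C)C(C)(C)C)(CO[Si](C)(C)C(C)(C)C)[C@H](O[Si](C)(C)C(C)(C)C)CC[C@@]2(C)C=C1I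
F7 | step 14 | (4aS,7R,8aR)-7-[(tert-butyldimethylsilyl)oxy]-8,8-bis{[(tert-butyldimethylsilyl)oxy]methyl}-3-[(dimethylamino)methyl]-4a-methyl-4a,5,6,7,8,8a-hexahydronaphthalen-2(1H)-one | O=C1C[C@H]2C(CO[Si](C)(C)C(C)(C)C)(CO[Si](C)(C)C(C)(C)C)[C@H](O[Si](C)(C)C(C)(C)C)CC[C@@]2(C)C=C1CN(C)C
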